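## Structural features

The target 19 is an isoflavone: a benzo ring A is fused along C4a–C8a to a 4-pyranone ring C (O1, C2–H, C3, C4=O), and a 4-hydroxyphenyl ring B is attached to C3 by a single bond. Ring A is pentasubstituted: only C5 carries hydrogen, C6 and C8 each carry a 3-methylbut-2-enyl chain, C7 carries a free hydroxyl between them, and C8a carries the ring oxygen. There is no stereocentre and no stereogenic double bond, so no adjacent stereocentres have to be related; the problem is purely one of regiochemistry. The fragile groups are the two trisubstituted alkenes, each ortho to the C7 phenol. Brønsted or Lewis acid closes them onto that oxygen as 2,2-dimethylchromans, and they do not tolerate hydrogenolysis, electrophilic halogen or strong oxidants; the pyranone is opened at C2 by hydroxide. The real difficulty is to place two C-prenyl groups at C6 and C8 and nowhere else (not on oxygen, not on ring B, not as 1,1-dimethylallyl isomers) in a contiguously substituted ring. The feature used is the oxygenation pattern of ring A: the oxygen-bearing C7 and C8a, together with the carboxyl-level C4 on C4a, alternate with C8, C6 and C4a, as in a poly-β-carbonyl chain C4–C4a–C8a–C8–C7–C6–C5 whose terminus C5 is at the aldehyde level. Ring A can therefore be closed by the single bond C4a–C5 from an open chain in which C6 and C8 are still sp3 and can be prenylated as enolates.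

## Logic of the disconnections

19 back to 18: the two O–Si bonds are cut. Both phenols must be masked through the organomagnesium and formamide-acetal steps, and silyl ethers are chosen because fluoride removes them without acid. The forward step must stay near neutral so that the C7 hydroxyl does not add to its neighbouring alkenes and the pyranone is not opened.

18 back to 16 (through 17): C2–C3 and C2–O1 are cut, which removes the one-carbon unit C2 and opens ring C to a 2-hydroxydeoxybenzoin. This is the most reliable way to close an isoflavone pyranone and it leaves a simple ketone. The forward step needs a non-acidic C1 reagent, a free C8a hydroxyl, and a blocked O7 so that the reagent cannot methylate it.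

16 back to 11 and 14 (through 15): the C3–C4 bond between the ketone carbon and the benzylic carbon is cut. In 11 the carbon C4 is an activated acyl carbon held in the acetonide, and the same step frees the C8a hydroxyl; the cut divides the molecule into a ring A half and a ring B half. The forward step needs a benzylic organomagnesium formed with little homocoupling, and addition that stops at the ketone.

14 back to 13 and 12: the C–Cl and O–Si bonds are cut; these are functional-group changes on a bought phenol. The only demand is silylation at the phenol and not at the benzylic alcohol.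

11 back to 10: the O7–Si bond is cut. A free phenoxide para to the acyl carbon would deactivate it towards 15 and consume reagent, so O7 is capped before the coupling.

10 back to 8 (through 9): the ring bond C4a–C5 is cut, with C7–OH returned to a ketone and C5 to a masked aldehyde. This is the central simplification: the arene and its regiochemical problem disappear, and all five substituents of ring A are fixed by chain connectivity. The forward step must free the aldehyde without harming the dioxinone or the alkenes and must cyclize through carbon, not oxygen. The acetal is kept until the flask in which the aldehyde is consumed, so the free 3-oxo aldehyde never has to be handled or alkylated. The two stereocentres of 8 are of no consequence.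

8 back to 7 and 2: the bond from C8 to the prenyl CH2 is cut. C8 lies between the C7 ketone and the vinylogous ester and is the most acidic position of 7, so the site of enolate formation is not in doubt. The forward step needs mono-alkylation at carbon.

7 back to 4 and 5 (through 6): the C7–C8 bond is cut, a Claisen-type acylation of the γ-anion of 5. 5 supplies C4, C4a, C8a and C8 with the C4 carboxyl and the C8a carbonyl already masked. Acylation must outrun proton transfer, and the product is more acidic than 5, so excess dienolate is required.

4 back to 3, and 3 back to 1 and 2: the ester C–O bond and the bond from C6 to its prenyl CH2 are cut. The acetal carbon of 1 becomes C5 and its α-carbon becomes C6. The enolate of 1 must be alkylated cold so that it does not expel methoxide.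

## Other disconnections considered

Alternative 1: The cut is at the two aryl–CH2 bonds C6–C1'' and C8–C1'' of an intact isoflavone, so none of the rings is built. Forward, daidzein A1 would be dibrominated and protected to 6,8-dibromo-7-(methoxymethoxy)-3-[4-(methoxymethoxy)phenyl]chromen-4-one A2. A2 would couple twice with tributyl(3-methylbut-2-enyl)stannane A3 under Pd(PPh3)4 (zerovalent palladium) to give 7-(methoxymethoxy)-3-[4-(methoxymethoxy)phenyl]-6,8-bis(3-methylbut-2-enyl)chromen-4-one A4, and acid would then remove both MOM groups.
- In favour: the isoflavone nucleus is bought, the sequence is about four steps, and each reaction is standard.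
- Against: ring B of A1 is also an activated phenol, so bromination at C6 and C8 only is not assured. An allylic stannane can transfer its group with allylic transposition, which would give 1,1-dimethylallyl isomers. The C8 bromide lies between two oxygen substituents, where coupling is slow and reduction of the C–Br bond competes. The final MOM cleavage needs acid exactly when the C7 hydroxyl sits between two prenyl alkenes. Stoichiometric tin must be removed.
- Comparison: on step economy this alternative is clearly the better plan (about four steps against eleven), and it equals the chosen plan in ending with one deprotection. On structure the chosen plan is stronger: the prenyl groups are placed on sp3 carbons by SN2 alkylation, their positions follow from chain connectivity and not from the directing effects of a phenol, and the only deprotection uses fluoride. On mechanism the alternative depends on two consecutive cross-couplings at hindered positions, the chosen plan on one intramolecular aldol closure.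

Alternative 2: Three bonds of ring A are cut, C7–C8, C4a–C8a and C6–C7, which leads back to two acyclic pieces. Forward, irradiation of (3E)-1-diazo-7-methylocta-3,6-dien-2-one A5 would trigger a Wolff rearrangement. The resulting ketene would add to triisopropyl[(5-methylhex-4-en-1-ynyl)oxy]silane A6, and four-electron ring opening, six-electron ring closure and tautomerization would give 2,6-bis(3-methylbut-2-enyl)-3-(triisopropylsilyloxy)phenol A7.
- In favour: the substitution pattern follows from a pericyclic cascade under neutral conditions, and both prenyl groups come from acyclic precursors. In that respect it is the equal of the chosen plan, since both build ring A from a chain and neither prenylates an arene. It is better in one respect: the two oxygens emerge differentiated, one free and one silylated.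
- Against: A7 carries hydrogen at C4a, so the C4 carbon is missing. An arylacetyl group would have to be introduced para to a free phenol by Friedel–Crafts-type chemistry, whose Lewis acids threaten the prenyl alkenes and the silyl ether. A5 and A6 each need several steps, A6 is a sensitive silyl ynol ether, and a photochemical step is required.
- Comparison: in the chosen plan C4 is present from the start as an activated acyl carbon, so the link to ring B is an addition and not an electrophilic aromatic substitution. On step economy this alternative is expected to be no shorter and probably longer once the acylation and ring C closure are counted.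

Alternative 3: The cut is at C4a–C5 and C8–C8a, so ring A is formed last on a finished pyranone. Forward, tert-butyl{[1-methoxy-7-methyl-2-(3-methylbut-2-enyl)octa-1,3,6-trien-3-yl]oxy}dimethylsilane A8 would add across the sulfonyl-bearing double bond of 3-(benzenesulfonyl)-5-[4-(tert-butyldimethylsilyloxy)phenyl]pyran-4-one A9. Loss of benzenesulfinic acid, methanol and the enol silyl group would give 3-[4-(tert-butyldimethylsilyloxy)phenyl]-7-hydroxy-6,8-bis(3-methylbut-2-enyl)chromen-4-one A10, one desilylation from 19.
- In favour: it is the most convergent plan. Rings B and C arrive in one piece, the polarity of diene and dienophile fixes the regiochemistry, and only a fluoride step follows. In convergence and in the number of steps after the key step it is better than the chosen plan.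
- Against: A9 is an unsymmetrical 3,5-disubstituted pyranone that needs its own synthesis. A8 is a hydrolytically sensitive bis(enol ether) that must be made by regio- and stereoselective enolization. It carries substituents at C6 and at the reacting terminus C8, which hinders the s-cis conformer, and the cycloaddition must create a fully substituted carbon at C4a. The aryl-bearing double bond of A9 is a second, if weaker, dienophile.
- Comparison: both plans form C4a–C5 and reach the arene by eliminations. The chosen plan forms that bond intramolecularly with C8–C8a already in place, which is entropically easier than an intermolecular cycloaddition of two hindered partners. Step economy is equal or better for the alternative only if A8 and A9 prove short to make.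

Key step: step 5

Assumption: 3, 4, 6 and 7 (one stereocentre each) and 8 and 9 (two each) are used as racemates or diastereomer mixtures, since step 5 makes these centres sp2; 9 is drawn as the keto aldehyde although it should exist largely as its enol.

Remark: the atom balance of step 5 (C22H34O6 plus water, minus two methanol, minus water, gives C20H26O4) confirms that 8 and 10 share one carbon skeleton and one ring numbering.

## Route

Step 1
Reactants: 1 methyl 3,3-dimethoxypropanoate; 2 1-bromo-3-methylbut-2-ene (prenyl bromide)
Product: 3 methyl 2-(dimethoxymethyl)-5-methylhex-4-enoate (racemic)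
Conditions: LiN(i-Pr)2, THF, −78 °C; then 2, DMPU, −78 to −30 °C
Reagents that add atoms: none
Why: Ester enolate alkylation; the lithium enolate of 1 is kept cold so that it does not expel methoxide, and the primary allylic bromide is attacked at CH2 in SN2 fashion, which keeps the linear prenyl connectivity; the new centre (future C6) is racemic and is erased in step 5.

Step 2
Reactants: 3 methyl 2-(dimethoxymethyl)-5-methylhex-4-enoate
Product: 4 2-(dimethoxymethyl)-5-methylhex-4-enoic acid (racemic)
Conditions: LiOH·H2O, THF–MeOH–H2O, rt; then 1 M HCl to pH 4, 0 °C
Reagents that add atoms: water O (delivered as hydroxide from LiOH, [Li+].[OH-])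
Why: Saponification; the acetal and the alkene are inert to hydroxide, and a brief cold acidification to pH 4 should leave the acetal intact.

Step 3
Reactants: 4 2-(dimethoxymethyl)-5-methylhex-4-enoic acid; 5 2,2,6-trimethyl-1,3-dioxin-4-one
Product: 7 6-[4,4-dimethoxy-3-(3-methylbut-2-enyl)-2-oxobutyl]-2,2-dimethyl-1,3-dioxin-4-one (racemic), via acyl imidazolide 6 (not isolated)
Conditions: 4, CDI, THF, rt; then added to 5 + LiN(i-Pr)2 (3 equiv each), THF, −78 to −40 °C; aq. NH4Cl
Reagents that add atoms: none
Why: Claisen-type C-acylation of the lithium dienolate of 5 at its γ-carbon (future C8) by the acyl imidazolide 6; 7 is more acidic than 5 and the liberated imidazole takes one equivalent of base, hence the excess dienolate, which also holds 7 as its unreactive enolate until the quench.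

Step 4
Reactants: 7 6-[4,4-dimethoxy-3-(3-methylbut-2-enyl)-2-oxobutyl]-2,2-dimethyl-1,3-dioxin-4-one; 2 1-bromo-3-methylbut-2-ene
Product: 8 6-[4,4-dimethoxy-1,3-bis(3-methylbut-2-enyl)-2-oxobutyl]-2,2-dimethyl-1,3-dioxin-4-one (mixture of diastereomers)
Conditions: NaH (1.0 equiv), THF, 0 °C; then 2 (1.0 equiv), 0 °C to rt
Reagents that add atoms: none
Why: Alkylation of a stabilized enolate; NaH deprotonates only the C8 methylene between the C7 ketone and the vinylogous ester, far more acidic than C6–H, and the soft anion should react at carbon with the primary allylic bromide by SN2; one equivalent each of base and 2 limits a second alkylation, and the new centre is irrelevant.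

Step 5
Reactants: 8 6-[4,4-dimethoxy-1,3-bis(3-methylbut-2-enyl)-2-oxobutyl]-2,2-dimethyl-1,3-dioxin-4-one
Product: 10 7-hydroxy-2,2-dimethyl-6,8-bis(3-methylbut-2-enyl)-1,3-benzodioxin-4-one, via keto aldehyde 9 (not isolated)
Conditions: TsOH·H2O (cat.), acetone–H2O, rt to 40 °C; NaHCO3 work-up; then Et3N, CH2Cl2, rt
Reagents that add atoms: none
Why: Acid-catalysed exchange with wet acetone should free the C5 aldehyde of 8 as 9 (largely its enol) without touching the dioxinone or the alkenes. Et3N then removes the C8 proton, the most acidic C–H because it lies between the C7 ketone and the vinylogous ester, and the resulting dienolate attacks the aldehyde carbon C5 through its α-carbon C4a. This is the base-mediated aldol aromatization known for dioxinone-masked di- and triketo chains on the way to resorcylates, here with an aldehyde in place of the terminal ketone. Ring A closes as a six-membered carbocycle in a 6-(enolexo)-exo-trig aldol, the only strain-free closure open to the chain. E1cB loss of water across C4a–C5 and enolization of the C7 ketone through the C6 hydrogen then give the phenol, so the carbinol centre and the two stereocentres of 8 all become sp2 and no stereocontrol is needed. The selectivity required is carbon over oxygen cyclization: the acetonide ties up the C4 carboxyl and the C8a carbonyl, so the enol oxygens find no ketone to attack and pyranone formation is blocked, while aromatization makes the carbon pathway irreversible. The minor keto form of the enolized 3-oxo aldehyde is the reactive electrophile and is drained through that irreversible step.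

Step 6
Reactants: 10 7-hydroxy-2,2-dimethyl-6,8-bis(3-methylbut-2-enyl)-1,3-benzodioxin-4-one
Product: 11 7-(tert-butyldimethylsilyloxy)-2,2-dimethyl-6,8-bis(3-methylbut-2-enyl)-1,3-benzodioxin-4-one
Conditions: TBSCl, imidazole, DMF, rt
Reagents that add atoms: tert-butyldimethylsilyl chloride CC(C)(C)[Si](C)(C)Cl
Why: Standard silylation of a phenol made fairly acidic by the para acyl group; it prevents a phenoxide para to C4 from deactivating the acyl carbon in step 9 and prevents O-methylation in step 10, and the two ortho CH2 groups shield the silyl ether afterwards.

Step 7
Reactants: 12 4-hydroxybenzyl alcohol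
Product: 13 [4-(triisopropylsilyloxy)phenyl]methanol
Conditions: NaH (1.0 equiv), THF–DMF, 0 °C; then TIPSCl, 0 °C to rt
Reagents that add atoms: triisopropylsilyl chloride CC(C)[Si](Cl)(C(C)C)C(C)C
Why: Chemoselective O-silylation through the phenoxide; one equivalent of NaH deprotonates only the phenol, much more acidic than the benzylic alcohol, and the phenoxide captures the silyl chloride; triisopropylsilyl is chosen because its aryl ether withstands the organomagnesium and the formamide acetal.

Step 8
Reactants: 13 [4-(triisopropylsilyloxy)phenyl]methanol
Product: 14 [4-(chloromethyl)phenoxy]triisopropylsilane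
Conditions: SOCl2, pyridine, CH2Cl2, 0 °C to rt
Reagents that add atoms: thionyl chloride ClS(Cl)=O
Why: Chlorination of a benzylic alcohol through its chlorosulfite; pyridine takes up HCl so the aryl silyl ether is spared, and the chloride is preferred to the bromide because it should give less homocoupling on magnesium insertion.

Step 9
Reactants: 11 7-(tert-butyldimethylsilyloxy)-2,2-dimethyl-6,8-bis(3-methylbut-2-enyl)-1,3-benzodioxin-4-one; 14 [4-(chloromethyl)phenoxy]triisopropylsilane
Product: 16 1-[4-(tert-butyldimethylsilyloxy)-2-hydroxy-3,5-bis(3-methylbut-2-enyl)phenyl]-2-[4-(triisopropylsilyloxy)phenyl]ethanone, via benzylic Grignard reagent 15 (not isolated)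
Conditions: 14, Mg turnings, THF, 0 °C (slow addition); then 11, THF, −78 to 0 °C (3 equiv of 15); aq. NH4Cl
Reagents that add atoms: none
Why: Nucleophilic acyl substitution of the salicylate acetonide by a Grignard reagent; the tetrahedral adduct collapses with loss of acetone to a magnesium phenoxide ortho to the new ketone, which is further protected as its enolate because the benzylic CH2 is acidic, so addition should stop at the ketone; the excess of 15 covers the reagent consumed by the released acetone and by that deprotonation.

Step 10
Reactants: 16 1-[4-(tert-butyldimethylsilyloxy)-2-hydroxy-3,5-bis(3-methylbut-2-enyl)phenyl]-2-[4-(triisopropylsilyloxy)phenyl]ethanone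
Product: 18 7-(tert-butyldimethylsilyloxy)-6,8-bis(3-methylbut-2-enyl)-3-[4-(triisopropylsilyloxy)phenyl]chromen-4-one, via enaminone 17 (not isolated)
Conditions: Me2NCH(OMe)2 (3 equiv), THF, 65 °C
Reagents that add atoms: N,N-dimethylformamide dimethyl acetal COC(OC)N(C)C
Why: Deoxybenzoin route to isoflavones; the formamide acetal aminomethylenates the activated CH2 to 17, the ortho phenol adds to the enaminone carbon in a 6-endo-trig conjugate addition and dimethylamine is lost to give the pyranone; the medium is non-acidic so the alkenes survive, and both silyl ethers keep the other oxygens from being methylated.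

Step 11
Reactants: 18 7-(tert-butyldimethylsilyloxy)-6,8-bis(3-methylbut-2-enyl)-3-[4-(triisopropylsilyloxy)phenyl]chromen-4-one
Product: 19 7-hydroxy-3-(4-hydroxyphenyl)-6,8-bis(3-methylbut-2-enyl)chromen-4-one (target)
Conditions: Bu4NF, AcOH, THF, 0 °C
Reagents that add atoms: none
Why: Fluoride cleavage of both aryl silyl ethers; the acetic acid buffer keeps the medium near neutral, so the pyranone is not opened by base and no acid strong enough to close the C7 hydroxyl onto a prenyl alkene is present.

## Compound list

1 | methyl 3,3-dimethoxypropanoate | COC(=O)CC(OC)OC | starting material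
2 | 1-bromo-3-methylbut-2-ene (prenyl bromide) | CC(C)=CCBr | starting material
3 | methyl 2-(dimethoxymethyl)-5-methylhex-4-enoate (racemic) | COC(=O)C(CC=C(C)C)C(OC)OC | intermediate
4 | 2-(dimethoxymethyl)-5-methylhex-4-enoic acid (racemic) | OC(=O)C(CC=C(C)C)C(OC)OC | intermediate
5 | 2,2,6-trimethyl-1,3-dioxin-4-one | CC1=CC(=O)OC(C)(C)O1 | starting material
6 | 2-(dimethoxymethyl)-1-(imidazol-1-yl)-5-methylhex-4-en-1-one (acyl imidazolide, racemic) | COC(OC)C(CC=C(C)C)C(=O)n1ccnc1 | intermediate (not isolated)
7 | 6-[4,4-dimethoxy-3-(3-methylbut-2-enyl)-2-oxobutyl]-2,2-dimethyl-1,3-dioxin-4-one (racemic) | CC(C)=CCC(C(OC)OC)C(=O)CC1=CC(=O)OC(C)(C)O1 | intermediate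
8 | 6-[4,4-dimethoxy-1,3-bis(3-methylbut-2-enyl)-2-oxobutyl]-2,2-dimethyl-1,3-dioxin-4-one (mixture of diastereomers) | CC(C)=CCC(C(OC)OC)C(=O)C(CC=C(C)C)C1=CC(=O)OC(C)(C)O1 | intermediate
9 | 6-[1,3-bis(3-methylbut-2-enyl)-2,4-dioxobutyl]-2,2-dimethyl-1,3-dioxin-4-one (keto aldehyde, largely enolized, mixture of diastereomers) | CC(C)=CCC(C=O)C(=O)C(CC=C(C)C)C1=CC(=O)OC(C)(C)O1 | intermediate (not isolated)
10 | 7-hydroxy-2,2-dimethyl-6,8-bis(3-methylbut-2-enyl)-1,3-benzodioxin-4-one | CC(C)=CCc1cc2C(=O)OC(C)(C)Oc2c(CC=C(C)C)c1O | intermediate
11 | 7-(tert-butyldimethylsilyloxy)-2,2-dimethyl-6,8-bis(3-methylbut-2-enyl)-1,3-benzodioxin-4-one | CC(C)=CCc1cc2C(=O)OC(C)(C)Oc2c(CC=C(C)C)c1O[Si](C)(C)C(C)(C)C | intermediate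
12 | 4-hydroxybenzyl alcohol | OCc1ccc(O)cc1 | starting material
13 | [4-(triisopropylsilyloxy)phenyl]methanol | OCc1ccc(O[Si](C(C)C)(C(C)C)C(C)C)cc1 | intermediate
14 | [4-(chloromethyl)phenoxy]triisopropylsilane | ClCc1ccc(O[Si](C(C)C)(C(C)C)C(C)C)cc1 | intermediate
15 | [4-(triisopropylsilyloxy)benzyl]magnesium chloride | Cl[Mg]Cc1ccc(O[Si](C(C)C)(C(C)C)C(C)C)cc1 | intermediate (not isolated)
16 | 1-[4-(tert-butyldimethylsilyloxy)-2-hydroxy-3,5-bis(3-methylbut-2-enyl)phenyl]-2-[4-(triisopropylsilyloxy)phenyl]ethanone | CC(C)=CCc1cc(C(=O)Cc2ccc(O[Si](C(C)C)(C(C)C)C(C)C)cc2)c(O)c(CC=C(C)C)c1O[Si](C)(C)C(C)(C)C | intermediate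
17 | 3-(dimethylamino)-1-[4-(tert-butyldimethylsilyloxy)-2-hydroxy-3,5-bis(3-methylbut-2-enyl)phenyl]-2-[4-(triisopropylsilyloxy)phenyl]prop-2-en-1-one (either double-bond isomer) | CN(C)C=C(C(=O)c1cc(CC=C(C)C)c(O[Si](C)(C)C(C)(C)C)c(CC=C(C)C)c1O)c1ccc(O[Si](C(C)C)(C(C)C)C(C)C)cc1 | intermediate (not isolated)
18 | 7-(tert-butyldimethylsilyloxy)-6,8-bis(3-methylbut-2-enyl)-3-[4-(triisopropylsilyloxy)phenyl]chromen-4-one | CC(C)=CCc1cc2c(=O)c(-c3ccc(O[Si](C(C)C)(C(C)C)C(C)C)cc3)coc2c(CC=C(C)C)c1O[Si](C)(C)C(C)(C)C | intermediate
19 | 7-hydroxy-3-(4-hydroxyphenyl)-6,8-bis(3-methylbut-2-enyl)chromen-4-one | CC(C)=CCc1cc2c(=O)c(-c3ccc(O)cc3)coc2c(CC=C(C)C)c1O | target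

## Step count and least certain steps

Total: 11 steps. Longest linear sequence: 9 steps (steps 1 to 6, then 9, 10 and 11); the ring B branch (steps 7 and 8) joins in step 9.

Step 5 (key step). Most likely to go wrong: unselective unmasking (loss of methanol to an enol ether instead of hydrolysis, or hydrolytic opening of the dioxinone) and, once the aldehyde is free, its resting as the hydrogen-bonded enol or enolate. Ring closure would then be slow, and oxygen attack at C8a with loss of acetone, or deformylation, could compete. Fallback, from 8 back to 10: the aldehyde is never set free. 8 is treated with TMSOTf and Et3N in CH2Cl2 from −78 to 0 °C, which should silylate the C7 ketone towards C8 to give 6-[4,4-dimethoxy-1,3-bis(3-methylbut-2-enyl)-2-(trimethylsilyloxy)but-1-enyl]-2,2-dimethyl-1,3-dioxin-4-one F1. The same silyl triflate ionizes the acetal, and the dienol ether closes on the oxocarbenium ion through C4a in a Mukaiyama-type acetal addition to give 5-methoxy-2,2-dimethyl-6,8-bis(3-methylbut-2-enyl)-4a,5-dihydro-1,3-benzodioxine-4,7(6H)-dione F2. Elimination of methanol with amine base and enolization lead to 10. No enol oxygen is free at any point, so oxygen cyclization is excluded; the point to watch is capture of the oxocarbenium ion by the C8 prenyl alkene.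

Step 9. Most likely to go wrong: homocoupling while the electron-rich benzylic organomagnesium is formed, and incomplete opening or a second addition because released acetone and the acidic ketone consume reagent unevenly. Fallback, from 11 back to 16: the benzylic carbanion is replaced by a carboxylate-stabilized one. Commercial 4-hydroxyphenylacetic acid is silylated (TIPSCl, imidazole, DMF; aqueous work-up hydrolyses the silyl ester) to 2-[4-(triisopropylsilyloxy)phenyl]acetic acid F3. Its dianion (2 equiv LiN(i-Pr)2, THF, −78 °C) is acylated by 11 to give 3-[4-(tert-butyldimethylsilyloxy)-2-hydroxy-3,5-bis(3-methylbut-2-enyl)phenyl]-3-oxo-2-[4-(triisopropylsilyloxy)phenyl]propanoic acid F4, which should lose carbon dioxide on mild acidification and gentle warming to give 16. Acylation of arylacetic acid dianions followed by decarboxylation is established chemistry and involves no benzylic halide.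

Step 4. Most likely to go wrong: competing O-alkylation of the delocalized anion, a second alkylation at C8, or attack through C4a. Fallback, from 5 back to 8: the order of bond formation is reversed. The lithium dienolate of 5 (LiN(i-Pr)2, THF–DMPU, −78 °C) is alkylated with 2 at the γ-carbon to give 2,2-dimethyl-6-(4-methylpent-3-enyl)-1,3-dioxin-4-one F5. F5 is deprotonated again at the CH2 next to the ring and acylated with the imidazolide 6 under the conditions of step 3, giving 8 directly. The ambident keto-dioxinone anion is thus never alkylated, at the cost of a less efficient acylation at a secondary carbon.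

Step 3. Most likely to go wrong: proton transfer from the α-branched acyl donor (or from the product) to the dienolate outrunning acylation, followed by β-loss of methoxide from the enolized acyl donor. Fallback, from 3 back to 7: the C7–C8 bond is made by aldol addition instead of acylation. 3 is reduced with i-Bu2AlH (CH2Cl2, −78 °C) to 2-(dimethoxymethyl)-5-methylhex-4-enal F6. The lithium dienolate of 5 adds through its γ-carbon to give 6-[2-hydroxy-4,4-dimethoxy-3-(3-methylbut-2-enyl)butyl]-2,2-dimethyl-1,3-dioxin-4-one F7, and oxidation with Dess–Martin periodinane buffered with NaHCO3 gives 7. Aldehydes react with this dienolate much faster than they are enolized, and the oxidation is neutral.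

## Further compounds

F1 | step 5 | 6-[4,4-dimethoxy-1,3-bis(3-methylbut-2-enyl)-2-(trimethylsilyloxy)but-1-enyl]-2,2-dimethyl-1,3-dioxin-4-one | COC(OC)C(CC=C(C)C)C(O[Si](C)(C)C)=C(CC=C(C)C)C1=CC(=O)OC(C)(C)O1
F2 | step 5 | 5-methoxy-2,2-dimethyl-6,8-bis(3-methylbut-2-enyl)-4a,5-dihydro-1,3-benzodioxine-4,7(6H)-dione | COC1C(CC=C(C)C)C(=O)C(CC=C(C)C)=C2OC(C)(C)OC(=O)C12
F3 | step 9 | 2-[4-(triisopropylsilyloxy)phenyl]acetic acid | OC(=O)Cc1ccc(O[Si](C(C)C)(C(C)C)C(C)C)cc1
F4 | step 9 | 3-[4-(tert-butyldimethylsilyloxy)-2-hydroxy-3,5-bis(3-methylbut-2-enyl)phenyl]-3-oxo-2-[4-(triisopropylsilyloxy)phenyl]propanoic acid | CC(C)=CCc1cc(C(=O)C(C(=O)O)c2ccc(O[Si](C(C)C)(C(C)C)C(C)C)cc2)c(O)c(CC=C(C)C)c1O[Si](C)(C)C(C)(C)C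
F5 | step 4 | 2,2-dimethyl-6-(4-methylpent-3-enyl)-1,3-dioxin-4-one | CC(C)=CCCC1=CC(=O)OC(C)(C)O1
F6 | step 3 | 2-(dimethoxymethyl)-5-methylhex-4-enal | COC(OC)C(CC=C(C)C)C=O
F7 | step 3 | 6-[2-hydroxy-4,4-dimethoxy-3-(3-methylbut-2-enyl)butyl]-2,2-dimethyl-1,3-dioxin-4-one | COC(OC)C(CC=C(C)C)C(O)CC1=CC(=O)OC(C)(C)O1
A1 | alternative 1 | 7-hydroxy-3-(4-hydroxyphenyl)chromen-4-one (daidzein) | O=c1c(-c2ccc(O)cc2)coc2cc(O)ccc12
A2 | alternative 1 | 6,8-dibromo-7-(methoxymethoxy)-3-[4-(methoxymethoxy)phenyl]chromen-4-one | COCOc1ccc(cc1)-c1coc2c(Br)c(OCOC)c(Br)cc2c1=O
A3 | alternative 1 | tributyl(3-methylbut-2-enyl)stannane | CCCC[Sn](CCCC)(CCCC)CC=C(C)C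
A4 | alternative 1 | 7-(methoxymethoxy)-3-[4-(methoxymethoxy)phenyl]-6,8-bis(3-methylbut-2-enyl)chromen-4-one | CC(C)=CCc1cc2c(=O)c(-c3ccc(OCOC)cc3)coc2c(CC=C(C)C)c1OCOC
A5 | alternative 2 | (3E)-1-diazo-7-methylocta-3,6-dien-2-one | [N-]=[N+]=CC(=O)/C=C/CC=C(C)C
A6 | alternative 2 | triisopropyl[(5-methylhex-4-en-1-ynyl)oxy]silane | CC(C)=CCC#CO[Si](C(C)C)(C(C)C)C(C)C
A7 | alternative 2 | 2,6-bis(3-methylbut-2-enyl)-3-(triisopropylsilyloxy)phenol | CC(C)=CCc1ccc(O[Si](C(C)C)(C(C)C)C(C)C)c(CC=C(C)C)c1O
A8 | alternative 3 | tert-butyl{[1-methoxy-7-methyl-2-(3-methylbut-2-enyl)octa-1,3,6-trien-3-yl]oxy}dimethylsilane (double-bond geometry not fixed) | COC=C(CC=C(C)C)C(O[Si](C)(C)C(C)(C)C)=CCC=C(C)C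
A9 | alternative 3 | 3-(benzenesulfonyl)-5-[4-(tert-butyldimethylsilyloxy)phenyl]pyran-4-one | O=c1c(-c2ccc(O[Si](C)(C)C(C)(C)C)cc2)cocc1S(=O)(=O)c1ccccc1
A10 | alternative 3 | 3-[4-(tert-butyldimethylsilyloxy)phenyl]-7-hydroxy-6,8-bis(3-methylbut-2-enyl)chromen-4-one | CC(C)=CCc1cc2c(=O)c(-c3ccc(O[Si](C)(C)C(C)(C)C)cc3)coc2c(CC=C(C)C)c1O
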